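At early times the electrophile in this flask is taken by two partners at once, the forward rate on the nucleophile standing at 0.82 of the rate on the protic impurity, and I want to know how far the nucleophile charge can carry it after that.

electrophile 0.10 M; nucleophile 0.150 M; protic impurity 0.0100 M; time 30 s

    electrophile + nucleophile ⇌ acid set free + target (K1 = 0.18, k1 = 0.48 L mol⁻¹ s⁻¹)
    nucleophile + acid set free ⇌ protonated nucleophile, settled at all times (K2 = 23000 L mol⁻¹)
    crystals ⇌ acid set free, rate k3*(cs3 - [acid set free]) while solid is left; crystals form when [acid set free] > cs3 (cs3 = 4.5 mM, k3 = 6.7 s⁻¹)
    electrophile + protic impurity → quenched substrate (k4 = 8.8 L mol⁻¹ s⁻¹)

- for acid set free the crystals are counted in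
- as a solid, counted per litre of solution: crystals
- run time (flask): 30 s

- part of the electrophile that has reacted at 30 s
- share of the unused nucleophile that is free and not bound as protonated nucleophile, at 30 s

I turn the constants into times and ratios at the charged amounts. The capture of acid set free stands at balance, with 3400 bound for each free at the charged nucleophile, so I count two nucleophiles per target, one consumed and one bound; that count also ties fr to c. Even with 0.0750 M of acid bound and the free nucleophile down to 1.50 mM, the balance leaves 2.17 mM of acid free, below the solubility of 4.5 mM, so I set the crystals aside. The protic impurity has a half-life of 0.788 s at the charged electrophile, shorter than the 9.6 s of the forward step on the nucleophile, so it takes its 10.0% of the electrophile charge early. That leaves 90.0% of the charge facing nucleophile pairs worth 75.0%, which makes the nucleophile, counted in pairs, the limiting reagent of what remains. My ceiling is therefore the impurity's share plus the share the nucleophile pairs can pay for, 85.0% of the electrophile charge. The last rung is the approach to that ceiling, with a time of 69.4 s reckoned from the excess electrophile, longer than the earlier times and longer than the 30 s of the run. So I commit to a c below the ceiling at 30 s, and my reckoning stops there.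

The forecast gives 67.3% and 38.2%, holding of the acid set free that “the nucleophile captures it almost completely”.

This flask gives 67.3% and 38.2% at 30 s. Left until 300 s, this flask reaches 81.2%, still under the ceiling. With 0.090 M of nucleophile and the other charges unchanged, the same count puts the ceiling at 55.0%, and that neighbour flask stands at 47.9% at 30 s, with 16% of its nucleophile still free.

All constants belong to no real substance; no experiment stands behind them.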